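**Assumption:** the target has no stereocentres; its only stereo-element is the (E)-enone, so "single enantiomer" is read as "single (E)-isomer".

## Retrosynthetic overview

1. Target 10 ⇐ global removal of three MOM groups from chalcone 9.
2. 9 ⇐ aryl–Cβ bond (not the usual Cα=Cβ aldol bond): OMe-directed ortho-metalation of arene 5, then Benary addition–elimination on enaminone 8, which acts as a β-acylvinyl cation equivalent.
3. 5 ⇐ aryl–C(quaternary) bond (not the usual O-prenyl Claisen): OMOM-directed ortho-metalation of 2, then Cu-catalysed SN2′ arylation of prenyl phosphate 4.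
4. 2 ⇐ 3-methoxycatechol; 8 ⇐ 4-hydroxyacetophenone + DMF-DMA; 4 ⇐ prenol.
5. No ring is formed: both benzene rings are purchased. Bond order is Ar–CMe2(vinyl) first, then Ar–CH=.

## Route

**Step 1**
Reactants: 1, 3-methoxycatechol (3-methoxybenzene-1,2-diol)
Product: 2, 1-methoxy-2,3-bis(methoxymethoxy)benzene
Conditions: MOMCl (2.5 equiv), i-Pr2NEt (3 equiv), CH2Cl2, 0 °C → rt
Reagents that add atoms: chloromethyl methyl ether (MOMCl), COCCl
Why: Williamson-type O-alkylation of both phenols gives acetal ethers that protect the catechol and serve as strong directing groups for the later ortho-lithiation.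

**Step 2**
Reactants: 3, prenol (3-methylbut-2-en-1-ol)
Product: 4, diethyl (3-methylbut-2-en-1-yl) phosphate
Conditions: ClP(O)(OEt)2, pyridine, cat. DMAP, CH2Cl2, 0 °C → rt; used promptly
Reagents that add atoms: diethyl chlorophosphate, CCOP(=O)(Cl)OCC
Why: O-phosphorylation of a primary allylic alcohol gives the leaving group best suited to γ-selective copper allylic substitution.

**Step 3**
Reactants: 2, 1-methoxy-2,3-bis(methoxymethoxy)benzene (1.5 equiv); 4, diethyl prenyl phosphate (limiting)
Product: 5, 1-methoxy-2,3-bis(methoxymethoxy)-4-(2-methylbut-3-en-2-yl)benzene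
Conditions: n-BuLi (1.0 equiv vs 2), THF, 0 °C; Et2AlCl, −78 °C → rt; then 4, IMesCuCl (5 mol %), THF, −30 → 0 °C
Reagents that add atoms: none
Why: Directed ortho-metalation occurs ortho to OMOM (a stronger director than OMe), and the derived ArAlEt2 transfers its aryl group through an NHC–Cu centre to the γ-carbon of the γ,γ-disubstituted allylic phosphate (Cu-catalysed SN2′ allylic substitution), forming the aryl-bearing quaternary carbon with its vinyl group; no stereocentre is created.

**Step 4**
Reactants: 6, 4-hydroxyacetophenone
Product: 7, 1-[4-(methoxymethoxy)phenyl]ethan-1-one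
Conditions: MOMCl, i-Pr2NEt, CH2Cl2, 0 °C → rt
Reagents that add atoms: chloromethyl methyl ether (MOMCl), COCCl
Why: Phenol O-alkylation masks the acidic OH, which would otherwise quench the aryl Grignard in step 6 and be O-methylated by DMF-DMA in step 5.

**Step 5**
Reactants: 7, 1-[4-(methoxymethoxy)phenyl]ethan-1-one
Product: 8, (E)-3-(dimethylamino)-1-[4-(methoxymethoxy)phenyl]prop-2-en-1-one
Conditions: DMF-DMA (2 equiv), toluene, 110 °C
Reagents that add atoms: N,N-dimethylformamide dimethyl acetal, COC(OC)N(C)C
Why: Condensation of the methyl ketone with the formamide acetal (enaminone formation) gives the stable, crystalline (E)-vinylogous amide as the thermodynamic product.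

**Step 6**
Reactants: 5, 1-methoxy-2,3-bis(methoxymethoxy)-4-(2-methylbut-3-en-2-yl)benzene (limiting); 8, the enaminone (1.3 equiv)
Product: 9, (E)-3-[2-methoxy-3,4-bis(methoxymethoxy)-5-(2-methylbut-3-en-2-yl)phenyl]-1-[4-(methoxymethoxy)phenyl]prop-2-en-1-one
Conditions: n-BuLi/TMEDA, THF, 0 °C → rt; MgBr2·OEt2, 0 °C; cannulate into 8, THF, 0 °C → rt; aq NH4Cl, then SiO2/cat. AcOH
Reagents that add atoms: none
Why: With both positions ortho to OMOM blocked, the only activated C–H is the one ortho to OMe (veratrole-type directed ortho-metalation), and the aryl Grignard adds 1,4 to the vinylogous amide and loses Me2NH on work-up (Benary reaction), giving the thermodynamically favoured (E)-enone.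

**Step 7**
Reactants: 9, the tris-MOM chalcone
Product: 10, (E)-3-[3,4-dihydroxy-2-methoxy-5-(2-methylbut-3-en-2-yl)phenyl]-1-(4-hydroxyphenyl)prop-2-en-1-one (target)
Conditions: 3 M aq HCl, MeOH/THF (degassed), 40 °C, under Ar
Reagents that add atoms: none
Why: Acid-catalysed acetal hydrolysis removes all three MOM ethers while leaving the aryl methyl ether, the (E)-enone and the unactivated monosubstituted vinyl group intact, and no 2′-OH is present to cyclise to a flavanone.

## Compound list

1 | 3-methoxycatechol | COc1cccc(O)c1O | starting material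
2 | 1-methoxy-2,3-bis(methoxymethoxy)benzene | COCOc1cccc(OC)c1OCOC | intermediate
3 | prenol (3-methylbut-2-en-1-ol) | CC(C)=CCO | starting material
4 | diethyl (3-methylbut-2-en-1-yl) phosphate | CCOP(=O)(OCC)OCC=C(C)C | intermediate
5 | 1-methoxy-2,3-bis(methoxymethoxy)-4-(2-methylbut-3-en-2-yl)benzene | C=CC(C)(C)c1ccc(OC)c(OCOC)c1OCOC | intermediate
6 | 4-hydroxyacetophenone | CC(=O)c1ccc(O)cc1 | starting material
7 | 1-[4-(methoxymethoxy)phenyl]ethan-1-one | CC(=O)c1ccc(OCOC)cc1 | intermediate
8 | (E)-3-(dimethylamino)-1-[4-(methoxymethoxy)phenyl]prop-2-en-1-one | CN(C)/C=C/C(=O)c1ccc(OCOC)cc1 | intermediate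
9 | (E)-3-[2-methoxy-3,4-bis(methoxymethoxy)-5-(2-methylbut-3-en-2-yl)phenyl]-1-[4-(methoxymethoxy)phenyl]prop-2-en-1-one | C=CC(C)(C)c1cc(/C=C/C(=O)c2ccc(OCOC)cc2)c(OC)c(OCOC)c1OCOC | intermediate
10 | (E)-3-[3,4-dihydroxy-2-methoxy-5-(2-methylbut-3-en-2-yl)phenyl]-1-(4-hydroxyphenyl)prop-2-en-1-one | C=CC(C)(C)c1cc(/C=C/C(=O)c2ccc(O)cc2)c(OC)c(O)c1O | target

## Summary

**Total steps:** 7.
**Longest linear sequence:** 4 (steps 1 → 3 → 6 → 7, from 3-methoxycatechol).

**Three steps most likely to fail**

1. **Step 6 (second ortho-metalation + Benary).** Risks are incomplete OMe-directed lithiation, 1,2-addition to the carbonyl, and a second addition to the chalcone formed. Fallback: quench the aryllithium with I2 (or iodinate 5 with NIS) and run a Mizoroki–Heck coupling of the aryl iodide with 1-[4-(methoxymethoxy)phenyl]prop-2-en-1-one. Last resort: DMF quench to the aldehyde and classical Claisen–Schmidt condensation.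
2. **Step 3 (Cu-catalysed SN2′ reverse prenylation).** Risks are competing SN2 attack giving the linear prenyl arene, and sluggish reaction of the ortho-OMOM aryl group when an achiral NHC is used. Fallback: reverse the polarity by quenching the aryllithium with I2 and coupling the aryl iodide with prenyl–Bpin under Pd-catalysed γ-selective Suzuki–Miyaura conditions. Alternatively, install the group by O-prenylation and aromatic Claisen rearrangement.
3. **Step 7 (global acidic MOM removal).** Risks are acid-promoted cyclisation of the free ortho-phenol onto the vinyl group (giving a dihydrobenzofuran) and air oxidation of the catechol. Fallback: redesign the protecting groups, carrying all three phenols as 1-ethoxyethyl acetals (ethyl vinyl ether/PPTS). These still direct ortho-lithiation but cleave with PPTS/MeOH at rt, well below the acidity that threatens the alkene.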